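## Structural features

The target is a 1,7,8,8a-tetrahydro-6H-isochromen-6-one: ring A (O18, C9, C10, C11, C16, C17) is a pyran fused through the C11–C16 bond to ring B (C11 to C16), a cyclohexenone with the C13 ketone, and C9 carries an (E)-alkenyl chain (C8=C7, C6, C5, C4) ending in a sec-butyl group. O18–C9=C10–C11=C12–C13=O is one continuous doubly vinylogous ester, so C11 and C13 together sit at the oxidation level of a 1,3-dicarbonyl unit. Ring B holds three adjacent stereocentres, C14 (tertiary carbinol with methyl), C15 (secondary carbinol) and C16 (ring-fusion methine bearing C17H2); the C14 and C15 hydroxyls are cis and the C15 hydroxyl is trans to C17. The chain holds three more in a row, C6 (tertiary allylic carbinol), C5 and C4, and the planar dienyl ether between the two triads prevents any stereochemical relay, so each half must be made enantiopure on its own. Fragile points are the β-hydroxy ketone O15/C13 (retro-aldol), the α-ketol at C14, the C16 hydrogen (vinylogously acidic, with leaving groups on C15 and C17) and the acid-labile tertiary allylic alcohol at C6. The real difficulty is the C14–C15–C16 triad on a ring whose two other oxygenated carbons must end differently, C13 as ketone and C11 as the carbon-substituted alkene terminus. The key step uses the fact that C14 and C15 are vicinal cis carbinol carbons next to C16, the retron of a reductive coupling of a C14 methyl ketone with a C15 aldehyde; because C11 and C13 both end as sp2 carbons, their configurations in the open-chain substrate are free and are chosen to steer the ring closure.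

## Logic of the disconnections

31 to 29: the O18–C9 bond of ring A is cut together with the five O–Si bonds. C9 is the δ-carbon of the C13-ketone-conjugated enyne of 29, so O17 can add in a 6-endo conjugate addition. This removes ring A and leaves a monocyclic enynone. The demand is that every hydroxyl of 29 is masked by a fluoride-labile silyl group and that O17 is the only oxygen able to reach C9.

29 to 19 and 28: the C10–C11 sp–sp2 bond is cut. This splits the molecule into an eight-carbon ring B half and an eleven-carbon chain half, each with three stereocentres, and needs no stereochemical communication. The forward coupling demands an enol triflate at C11 with the carbonyl at C13, and a terminal alkyne with the E alkene already in place.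

19 back to 15 (through 18, 17, 16): no skeletal bond is cut; C11 and C13 are taken back from sp2 carbons to protected carbinols. The gain is that two disposable stereocentres become available as control elements for ring formation. The demand is that the groups on O11 and O13 leave together while O14, O15 and O17 stay masked, and that O17 can be freed at the very end. A benzyl ether on O17 could not be removed once alkyne and alkenes are present, and silyl ethers on O11 and O13 could not be told apart from those on the new diol. The roles are therefore exchanged: benzyl on O11 and O13 (hydrogenolysed while ring B is saturated), silyl on O14, O15 and O17. Sulfonylation of 18 must also occur at O11.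

15 to 14: the C14–C15 bond is cut (key step). Ring B opens to an acyclic keto aldehyde whose only lasting stereocentre is C16. The cis-diol must form trans to C17, which needs a chair with the C16 substituent equatorial. An O11 cis to C17 would force either O11 and O13 into a 1,3-diaxial pair or C17 into an axial position, and it is also not what a Z allylboron reagent delivers. C11 is therefore given the configuration of the syn adduct (O11 trans to C17 in the ring), while C13 keeps the L-malic configuration, which places O13 on the face opposite the new diol.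

14 to 10 (through 12 and 11): the C15=CH2 bond (ozonolysis retron), the C14–CH3 bond (ketone from a Weinreb amide) and the O11–benzyl bond are cut. This leads back to a homoallylic alcohol that carries C17 already protected. The demand is an order of events that makes the epimerisable C15 aldehyde last.

10 to 4 and 8: the C11–C16 bond is cut. One allylboration sets C16, the only ring stereocentre carried from here to 31, and C11. The demand is a geometrically pure Z boronate (syn relation) and attack on the Re face of the aldehyde.

8 to 6 and 7, 6 to 5; 4 to 3, 2 and 1: the boronate comes from cis-2-butene-1,4-diol by silylation and Z-retentive cross-metathesis. The C11–C14 piece is the lactone 1, which supplies C13 from the chiral pool. The demand is differentiation of the two termini (C14 as acyl, C11 as aldehyde) without touching C13.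

28 to 20 (through 27, 25, 24, 22 and 21; 23 supplies C7 to C10): the O–Si bonds, the C7=C8 alkene (from an alkyne), the C6–CH3 bond and the C6–C7 acyl bond are cut. C4 and C5 come from D-isoleucine, and C6 is set by chelate-controlled methyl addition. The demand is that the methyl group, not the unsaturated chain, is the nucleophile, because only that order gives the required C5/C6 relation under chelation.

## Other disconnections considered

Alternative 1: The cut is at C15–O (as C15–B) and C16–C17 of ring B. In the forward step a monovalent copper boryl complex (CuCl, a Josiphos-type bisphosphine, NaOtBu, B2pin2) adds to one enantiotopic enone half of the quinol ether A2, made from p-cresol A3 by oxidative dearomatisation and methoxymethylation. The C16 enolate is then trapped by formaldehyde to give A1.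
- In its favour: C14, C15 and C16 arise in one catalytic operation from an achiral dienone. On step economy this is clearly better than the chosen plan, which needs ten steps to reach 15.
- Against it: three selectivities must coincide (choice of alkene, addition syn to the C14 ether oxygen, intermolecular capture by formaldehyde before protonation). The β-boryl β′-hydroxy ketone A1 is prone to dehydration and retro-aldol. A1 also has its carbonyl at C11 and its alkene at C12=C13, so the C10 carbon and the C13 oxygen need an alkynyl addition and an oxidative 1,3-transposition with a hexavalent chromium reagent on a fragile substrate. The tertiary methoxymethyl ether needs acid for removal.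
- Comparison: the chosen plan is longer, but each stereocentre has its own well-understood control element, and ring B arrives with the C11/C13 dioxygenation that the endgame uses directly. The formaldehyde capture has less support than a pinacol cyclisation.

Alternative 2: The cut is at C14–O and O18–C17. In the forward step a flavin-dependent monooxygenase (FAD, NADPH, O2) hydroxylates C14 of the benzaldehyde A5; the dienone then closes ring A and dehydrates to the azaphilone A4.
- In its favour: it is biomimetic and needs no protecting groups. The whole skeleton and the C14 quaternary carbinol are made in one step. For C14 and for convergence up to A4 it is the equal or the better of the chosen plan.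
- Against it: acceptance of a substrate with the dihydroxylated chain is uncertain. A4 is two oxidation levels too high at C15 to C17. The O18–C17=C16–C15=O unit must be reduced 1,4 with protonation at C16 from the right face, and the C15 ketone reduced cis to O14, all beside the more electrophilic C9=C10–C11=C12–C13=O dienone and with no evident control element. A4 is also sensitive to nucleophiles at C17.
- Comparison: it is shorter on paper, but it moves the stereochemical problem of C15 and C16 to the last, least selective steps. The chosen plan makes these centres at the correct oxidation level.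

Alternative 3: The cut is at C9=C10 of ring A after an O18–C9 ester tether. In the forward step a titanium ethylidene (TiCl4, Zn, catalytic PbCl2, TMEDA, CH3CHBr2) exchanges onto the C10 vinyl group of ester A7, and the new titanium alkylidene olefinates the C9 ester carbonyl to give A6.
- In its favour: the fragments are joined by esterification, which is at least as reliable as the Sonogashira coupling. Ring A forms directly as the enol ether without base. No regiochemical question of enol sulfonylation arises, and on that point it is better.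
- Against it: the C9 carbonyl belongs to a conjugated enoate whose own C8=C7 alkene can exchange with the titanium alkylidene. The C10 vinyl group is part of a diene. A large excess of a Lewis-acidic low-valent titanium and zinc mixture meets five silyl ethers and a tertiary allylic ether. C13 must afterwards be freed and oxidised selectively. The ring B half still needs a C11 enol triflate (for a vinyl coupling), so nothing is saved there.
- Comparison: the step count is about equal. The chosen conjugate-addition closure is milder and uses the polarisation of the enynone, and the chosen plan leaves C13 at the ketone level throughout the endgame.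

Key step: step 10

Assumption: atom numbers follow the ring numbering (O18, C9 to C17); in the chain C8 and C7 are the alkene carbons, C6 the tertiary carbinol, C5 the secondary carbinol and C4 the methyl-bearing methine.
Assumption: lactone 1, the cyclised form of the 2,4-dihydroxybutanoic acid that L-malic acid gives on reduction of its C4 carboxyl group, is bought as such.

Step 1
Reactants: 1 (3S)-3-hydroxyoxolan-2-one
Product: 2 (3S)-3-(benzyloxy)oxolan-2-one
Conditions: BnOC(=NH)CCl3, TfOH (cat.), CH2Cl2–cyclohexane, 0 °C to rt
Reagents that add atoms: benzyl 2,2,2-trichloroacetimidate, N=C(OCc1ccccc1)C(Cl)(Cl)Cl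
Why: Acid-catalysed O-benzylation with the trichloroacetimidate avoids base, so the lactone α-centre (C13) is not epimerised; benzyl is chosen because it can be hydrogenolysed after ring B is closed while silyl ethers stay.

Step 2
Reactants: 2 (3S)-3-(benzyloxy)oxolan-2-one
Product: 3 (2S)-2-(benzyloxy)-4-hydroxy-N-methoxy-N-methylbutanamide
Conditions: MeNHOMe·HCl, AlMe3, CH2Cl2, 0 °C to rt
Reagents that add atoms: N,O-dimethylhydroxylamine hydrochloride, CNOC.Cl
Why: Aminolysis of the lactone by the aluminium amide (Weinreb amide formation) differentiates the termini: C14 stays at the acyl level and C11 is released as a primary alcohol.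

Step 3
Reactants: 3 (2S)-2-(benzyloxy)-4-hydroxy-N-methoxy-N-methylbutanamide
Product: 4 (2S)-2-(benzyloxy)-N-methoxy-N-methyl-4-oxobutanamide
Conditions: Dess–Martin periodinane, NaHCO3, CH2Cl2, 0 °C to rt
Reagents that add atoms: none
Why: Dess–Martin oxidation gives the C11 aldehyde under buffered conditions that should not eliminate the β-benzyloxy group; the aldehyde is used at once.

Step 4
Reactants: 5 (Z)-but-2-ene-1,4-diol
Product: 6 (Z)-1,4-bis[(tert-butyldiphenylsilyl)oxy]but-2-ene
Conditions: TBDPSCl (2.2 equiv), imidazole, DMF, rt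
Reagents that add atoms: tert-butyl(chloro)diphenylsilane, CC(C)(C)[Si](Cl)(c1ccccc1)c1ccccc1
Why: Exhaustive silylation; the symmetrical bis(silyl ether) keeps the Z alkene and offers both halves to the metathesis, and the robust silyl group later survives acid-catalysed benzylation.

Step 5
Reactants: 6 (Z)-1,4-bis[(tert-butyldiphenylsilyl)oxy]but-2-ene; 7 2-allyl-4,4,5,5-tetramethyl-1,3,2-dioxaborolane
Product: 8 (Z)-tert-butyldiphenyl{[4-(4,4,5,5-tetramethyl-1,3,2-dioxaborolan-2-yl)but-2-en-1-yl]oxy}silane
Conditions: Ru(=CH-C6H4-2-OiPr)(SIMes)(3,6-Cl2C6H2S2) (5 mol%), THF, 22 °C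
Reagents that add atoms: none
Why: Z-retentive olefin cross-metathesis: the ruthenium dithiolate carbene (SIMes = 1,3-dimesitylimidazolidin-2-ylidene) forms all-syn metallacyclobutanes, so a Z alkene partner should give the Z allylboronate, with ethene as the only co-product.

Step 6
Reactants: 4 (2S)-2-(benzyloxy)-N-methoxy-N-methyl-4-oxobutanamide; 8 (Z)-tert-butyldiphenyl{[4-(4,4,5,5-tetramethyl-1,3,2-dioxaborolan-2-yl)but-2-en-1-yl]oxy}silane
Product: 10 (2S,4S,5R)-2-(benzyloxy)-5-{[(tert-butyldiphenylsilyl)oxy]methyl}-4-hydroxy-N-methoxy-N-methylhept-6-enamide, via pinacol borate 9 (not isolated)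
Conditions: (R)-3,3'-bis(2,4,6-triisopropylphenyl)-1,1'-binaphthyl-2,2'-diyl hydrogen phosphate (5 mol%), 4 Å MS, toluene, −30 °C; aqueous work-up
Reagents that add atoms: none
Why: Chiral Brønsted acid-catalysed allylboration (crotylboration type) through a closed chair transition state: the Z geometry of 8 gives the syn relation between O11 and the C16 silyloxymethyl group, and the (R)-acid is chosen to direct the boronate to the Re face of the aldehyde, setting C11 (S) and C16 (R); the Weinreb amide is inert.

Step 7
Reactants: 10 (2S,4S,5R)-2-(benzyloxy)-5-{[(tert-butyldiphenylsilyl)oxy]methyl}-4-hydroxy-N-methoxy-N-methylhept-6-enamide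
Product: 11 (2S,4S,5R)-2,4-bis(benzyloxy)-5-{[(tert-butyldiphenylsilyl)oxy]methyl}-N-methoxy-N-methylhept-6-enamide
Conditions: BnOC(=NH)CCl3, TfOH (cat.), CH2Cl2–cyclohexane, 0 °C
Reagents that add atoms: benzyl 2,2,2-trichloroacetimidate, N=C(OCc1ccccc1)C(Cl)(Cl)Cl
Why: Acid-catalysed imidate benzylation of the secondary alcohol; an alkoxide at O11 is avoided because it could take the silyl group from O17 or epimerise C13.

Step 8
Reactants: 11 (2S,4S,5R)-2,4-bis(benzyloxy)-5-{[(tert-butyldiphenylsilyl)oxy]methyl}-N-methoxy-N-methylhept-6-enamide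
Product: 12 (3S,5S,6R)-3,5-bis(benzyloxy)-6-{[(tert-butyldiphenylsilyl)oxy]methyl}oct-7-en-2-one
Conditions: MeMgBr, THF, 0 °C
Reagents that add atoms: methylmagnesium bromide, C[Mg]Br
Why: Weinreb ketone synthesis: the chelated magnesium adduct stops after one addition and gives the C14 methyl ketone on work-up without enolisation at C13.

Step 9
Reactants: 12 (3S,5S,6R)-3,5-bis(benzyloxy)-6-{[(tert-butyldiphenylsilyl)oxy]methyl}oct-7-en-2-one
Product: 14 (2R,3S,5S)-3,5-bis(benzyloxy)-2-{[(tert-butyldiphenylsilyl)oxy]methyl}-6-oxoheptanal, via ozonide 13 (not isolated)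
Conditions: O3, CH2Cl2, −78 °C (Sudan red end point); then PPh3, −78 °C to rt
Reagents that add atoms: ozone, [O-][O+]=O
Why: Ozonolysis with reductive work-up unmasks the C15 aldehyde; the indicator dye stops ozone before the benzyl ethers are attacked, and the aldehyde is used crude to protect the C16 centre.

Step 10
Reactants: 14 (2R,3S,5S)-3,5-bis(benzyloxy)-2-{[(tert-butyldiphenylsilyl)oxy]methyl}-6-oxoheptanal
Product: 15 (1S,2S,3S,5S,6S)-3,5-bis(benzyloxy)-6-{[(tert-butyldiphenylsilyl)oxy]methyl}-2-methylcyclohexane-1,2-diol
Conditions: tin cathode, magnesium anode, Et4NOTs, iPrOH–DMF, constant current (about 2.5 F/mol), undivided cell, 0 °C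
Reagents that add atoms: none
Why: The cathode transfers one electron to the C15 aldehyde, the more easily reduced carbonyl, and the ketyl radical anion, paired with divalent magnesium ions from the anode, attacks the C14 carbonyl carbon in a 6-exo-trig closure of ring B; a second electron and protonation by isopropanol give the diol. The closest known reaction type is the electroreductive or SmI2-mediated intramolecular pinacol coupling of keto aldehydes to cis-cycloalkane-1,2-diols. The closure should pass through a chair in which the C16 silyloxymethyl group and O11 are equatorial, which is possible only because O11 is trans to C17. C15 is controlled by C16: its oxygen takes the equatorial position trans to C17. C14 is controlled by the magnesium bridge and by C13: its oxygen is axial, gauche to O15 (cis-diol) and antiperiplanar to the axial O13, with the methyl group equatorial. The competing cis-diol on the other face would need an axial methyl group and a 1,3-diaxial O13/O15 pair. The step needs reduction of the aldehyde before the ketone and inert ethers; the potential gap between aldehyde and ketone, the non-reducible benzyl and silyl ethers and the protic medium (which limits alkoxide-induced epimerisation at C16) secure this.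

Step 11
Reactants: 15 (1S,2S,3S,5S,6S)-3,5-bis(benzyloxy)-6-{[(tert-butyldiphenylsilyl)oxy]methyl}-2-methylcyclohexane-1,2-diol
Product: 16 bis(triethylsilyl) ether of 15 at O14 and O15
Conditions: TESOTf (3 equiv), 2,6-lutidine, CH2Cl2, −78 to 0 °C
Reagents that add atoms: triethylsilyl trifluoromethanesulfonate, CC[Si](CC)(CC)OS(=O)(=O)C(F)(F)F
Why: The silyl triflate silylates the secondary and the hindered tertiary hydroxyl; triethylsilyl ethers survive hydrogenolysis in ethyl acetate and leave with fluoride at the end.

Step 12
Reactants: 16 bis(triethylsilyl) ether of 15 at O14 and O15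
Product: 17 (1S,3S,4R,5S,6R)-6-{[(tert-butyldiphenylsilyl)oxy]methyl}-4-methyl-4,5-bis[(triethylsilyl)oxy]cyclohexane-1,3-diol
Conditions: H2 (1 atm), Pd(OH)2/C, EtOAc, rt
Reagents that add atoms: none
Why: Hydrogenolysis removes both sacrificial benzyl ethers at the only stage where the molecule has no alkene or alkyne; the silyl ethers are inert in ethyl acetate.

Step 13
Reactants: 17 (1S,3S,4R,5S,6R)-6-{[(tert-butyldiphenylsilyl)oxy]methyl}-4-methyl-4,5-bis[(triethylsilyl)oxy]cyclohexane-1,3-diol
Product: 18 (4S,5S,6S)-6-{[(tert-butyldiphenylsilyl)oxy]methyl}-4-methyl-4,5-bis[(triethylsilyl)oxy]cyclohexane-1,3-dione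
Conditions: Dess–Martin periodinane (3 equiv), NaHCO3, CH2Cl2, rt
Reagents that add atoms: none
Why: Double Dess–Martin oxidation gives the 1,3-dione (largely enolised), deleting the C11 and C13 stereocentres as planned; the buffer protects the silyl ethers and the enol form shields C16 from deprotonation.

Step 14
Reactants: 18 (4S,5S,6S)-6-{[(tert-butyldiphenylsilyl)oxy]methyl}-4-methyl-4,5-bis[(triethylsilyl)oxy]cyclohexane-1,3-dione
Product: 19 (4S,5S,6S)-6-{[(tert-butyldiphenylsilyl)oxy]methyl}-4-methyl-3-oxo-4,5-bis[(triethylsilyl)oxy]cyclohex-1-en-1-yl trifluoromethanesulfonate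
Conditions: PhNTf2, Et3N, CH2Cl2, 0 °C to rt
Reagents that add atoms: N-phenylbis(trifluoromethanesulfonimide), O=S(=O)(N(c1ccccc1)S(=O)(=O)C(F)(F)F)C(F)(F)F
Why: O-sulfonylation of the dione enolate should occur at the less hindered oxygen: O13 is flanked by the fully substituted C14, O11 by the tertiary C16, the bias known for 4,4-disubstituted cyclohexane-1,3-diones; this gives the vinylogous acyl triflate with the C13 carbonyl retained.

Step 15
Reactants: 20 D-isoleucine
Product: 21 (2R,3R)-2-hydroxy-3-methylpentanoic acid
Conditions: NaNO2, 1 M H2SO4, 0 °C to rt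
Reagents that add atoms: water, O
Why: Diazotisation of the α-amino acid proceeds through the α-lactone (double inversion), so C5 is formed with net retention and C4 is untouched.

Step 16
Reactants: 21 (2R,3R)-2-hydroxy-3-methylpentanoic acid
Product: 22 (2R,3R)-2-hydroxy-N-methoxy-N,3-dimethylpentanamide
Conditions: MeNHOMe·HCl, EDC·HCl, 1-hydroxybenzotriazole, N-methylmorpholine, CH2Cl2, 0 °C to rt
Reagents that add atoms: N,O-dimethylhydroxylamine hydrochloride, CNOC.Cl
Why: Carbodiimide amide coupling gives the Weinreb amide; the active ester reacts with the amine faster than with the hindered secondary hydroxyl.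

Step 17
Reactants: 22 (2R,3R)-2-hydroxy-N-methoxy-N,3-dimethylpentanamide; 23 1,4-bis(trimethylsilyl)buta-1,3-diyne
Product: 24 (6R,7R)-6-hydroxy-7-methyl-1-(trimethylsilyl)nona-1,3-diyn-5-one
Conditions: 23 (2.6 equiv), MeLi·LiBr, THF, rt; then 22, −78 to 0 °C; aq. NH4Cl
Reagents that add atoms: none
Why: MeLi removes one silyl group of 23 to give the lithium diynide; the first equivalent deprotonates the hydroxyl, the second adds to the Weinreb amide, and the chelated adduct collapses to the ynone only on quench, so no over-addition occurs.

Step 18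
Reactants: 24 (6R,7R)-6-hydroxy-7-methyl-1-(trimethylsilyl)nona-1,3-diyn-5-one
Product: 25 (5S,6R,7R)-5,7-dimethyl-1-(trimethylsilyl)nona-1,3-diyne-5,6-diol
Conditions: MeMgBr (3 equiv), Et2O–CH2Cl2, −78 °C
Reagents that add atoms: methylmagnesium bromide, C[Mg]Br
Why: Cram chelate addition: the first equivalent forms the magnesium alkoxide at O5, which chelates the C6 carbonyl, and methyl attacks from the face opposite the sec-butyl group, setting C6 (S); 1,2-addition at −78 °C should outrun conjugate addition.

Step 19
Reactants: 25 (5S,6R,7R)-5,7-dimethyl-1-(trimethylsilyl)nona-1,3-diyne-5,6-diol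
Product: 27 (3E,5S,6R,7R)-5,7-dimethylnon-3-en-1-yne-5,6-diol, via silylated enynediol 26 (not isolated)
Conditions: NaAlH2(OCH2CH2OMe)2, THF, 0 °C to rt; then MeOH, K2CO3, rt
Reagents that add atoms: none
Why: Hydroxyl-directed trans-hydroalumination (propargylic alcohol reduction) reduces only the triple bond next to the C6 alkoxide and gives the E alkene C7=C8; the basic methanol quench then cleaves the alkynyl C–Si bond.

Step 20
Reactants: 27 (3E,5S,6R,7R)-5,7-dimethylnon-3-en-1-yne-5,6-diol
Product: 28 (3E,5S,6R,7R)-5,7-dimethyl-5,6-bis[(triethylsilyl)oxy]non-3-en-1-yne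
Conditions: TESOTf (3 equiv), 2,6-lutidine, CH2Cl2, −78 to 0 °C
Reagents that add atoms: triethylsilyl trifluoromethanesulfonate, CC[Si](CC)(CC)OS(=O)(=O)C(F)(F)F
Why: Silyl triflate silylation of the secondary and the tertiary allylic hydroxyl; the terminal alkyne C–H is not silylated by this weak base.

Step 21
Reactants: 19 (4S,5S,6S)-6-{[(tert-butyldiphenylsilyl)oxy]methyl}-4-methyl-3-oxo-4,5-bis[(triethylsilyl)oxy]cyclohex-1-en-1-yl trifluoromethanesulfonate; 28 (3E,5S,6R,7R)-5,7-dimethyl-5,6-bis[(triethylsilyl)oxy]non-3-en-1-yne
Product: 29 enynone in which the C10 alkyne carbon of 28 replaces the triflate at C11 of 19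
Conditions: PdCl2(PPh3)2 (5 mol%), CuI (10 mol%), iPr2NEt, THF, rt
Reagents that add atoms: none
Why: Sonogashira coupling: the vinylogous acyl triflate adds readily to zerovalent palladium, and a hindered tertiary amine is used because a secondary amine would displace the triflate by addition–elimination.

Step 22
Reactants: 29 enynone in which the C10 alkyne carbon of 28 replaces the triflate at C11 of 19
Product: 31 (7S,8S,8aS)-3-[(1E,3S,4R,5R)-3,4-dihydroxy-3,5-dimethylhept-1-en-1-yl]-7,8-dihydroxy-7-methyl-1,7,8,8a-tetrahydro-6H-isochromen-6-one, via pentaol enynone 30 (not isolated)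
Conditions: TBAF, AcOH, THF, 0 °C to rt
Reagents that add atoms: none
Why: Fluoride cleaves all five silyl ethers and the freed C17 hydroxyl adds to C9, the δ-carbon of the enynone (1,6-oxa-Michael addition, 6-endo-dig), with protonation at C10 giving the dienyl ether of ring A; attack at C10 would be anti-Michael and O15 would have to form a bridged ring, and the acetic acid buffer limits retro-aldol cleavage.

Compound list

1 | (3S)-3-hydroxyoxolan-2-one | O[C@H]1CCOC1=O | starting material
2 | (3S)-3-(benzyloxy)oxolan-2-one | O=C1OCC[C@@H]1OCc1ccccc1 | intermediate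
3 | (2S)-2-(benzyloxy)-4-hydroxy-N-methoxy-N-methylbutanamide | CON(C)C(=O)[C@@H](OCc1ccccc1)CCO | intermediate
4 | (2S)-2-(benzyloxy)-N-methoxy-N-methyl-4-oxobutanamide | CON(C)C(=O)[C@@H](OCc1ccccc1)CC=O | intermediate
5 | (Z)-but-2-ene-1,4-diol | OC/C=C\CO | starting material
6 | (Z)-1,4-bis[(tert-butyldiphenylsilyl)oxy]but-2-ene | CC(C)(C)[Si](c1ccccc1)(c1ccccc1)OC/C=C\CO[Si](c1ccccc1)(c1ccccc1)C(C)(C)C | intermediate
7 | 2-allyl-4,4,5,5-tetramethyl-1,3,2-dioxaborolane | C=CCB1OC(C)(C)C(C)(C)O1 | starting material
8 | (Z)-tert-butyldiphenyl{[4-(4,4,5,5-tetramethyl-1,3,2-dioxaborolan-2-yl)but-2-en-1-yl]oxy}silane | CC(C)(C)[Si](c1ccccc1)(c1ccccc1)OC/C=C\CB1OC(C)(C)C(C)(C)O1 | intermediate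
9 | O11 pinacol borate of 10 | CON(C)C(=O)[C@@H](OCc1ccccc1)C[C@H](OB1OC(C)(C)C(C)(C)O1)[C@@H](CO[Si](c1ccccc1)(c1ccccc1)C(C)(C)C)C=C | intermediate (not isolated)
10 | (2S,4S,5R)-2-(benzyloxy)-5-{[(tert-butyldiphenylsilyl)oxy]methyl}-4-hydroxy-N-methoxy-N-methylhept-6-enamide | CON(C)C(=O)[C@@H](OCc1ccccc1)C[C@H](O)[C@@H](CO[Si](c1ccccc1)(c1ccccc1)C(C)(C)C)C=C | intermediate
11 | (2S,4S,5R)-2,4-bis(benzyloxy)-5-{[(tert-butyldiphenylsilyl)oxy]methyl}-N-methoxy-N-methylhept-6-enamide | CON(C)C(=O)[C@@H](OCc1ccccc1)C[C@H](OCc1ccccc1)[C@@H](CO[Si](c1ccccc1)(c1ccccc1)C(C)(C)C)C=C | intermediate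
12 | (3S,5S,6R)-3,5-bis(benzyloxy)-6-{[(tert-butyldiphenylsilyl)oxy]methyl}oct-7-en-2-one | CC(=O)[C@@H](OCc1ccccc1)C[C@H](OCc1ccccc1)[C@@H](CO[Si](c1ccccc1)(c1ccccc1)C(C)(C)C)C=C | intermediate
13 | ozonide (1,2,4-trioxolane) of 12, both epimers at the trioxolane carbon | CC(=O)[C@@H](OCc1ccccc1)C[C@H](OCc1ccccc1)[C@@H](CO[Si](c1ccccc1)(c1ccccc1)C(C)(C)C)C1OCOO1 | intermediate (not isolated)
14 | (2R,3S,5S)-3,5-bis(benzyloxy)-2-{[(tert-butyldiphenylsilyl)oxy]methyl}-6-oxoheptanal | CC(=O)[C@@H](OCc1ccccc1)C[C@H](OCc1ccccc1)[C@@H](CO[Si](c1ccccc1)(c1ccccc1)C(C)(C)C)C=O | intermediate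
15 | (1S,2S,3S,5S,6S)-3,5-bis(benzyloxy)-6-{[(tert-butyldiphenylsilyl)oxy]methyl}-2-methylcyclohexane-1,2-diol | c1ccccc1CO[C@H]2C[C@H](OCc1ccccc1)[C@@](C)(O)[C@@H](O)[C@@H]2CO[Si](c1ccccc1)(c1ccccc1)C(C)(C)C | intermediate
16 | bis(triethylsilyl) ether of 15 at O14 and O15 | c1ccccc1CO[C@H]2C[C@H](OCc1ccccc1)[C@@](C)(O[Si](CC)(CC)CC)[C@@H](O[Si](CC)(CC)CC)[C@@H]2CO[Si](c1ccccc1)(c1ccccc1)C(C)(C)C | intermediate
17 | (1S,3S,4R,5S,6R)-6-{[(tert-butyldiphenylsilyl)oxy]methyl}-4-methyl-4,5-bis[(triethylsilyl)oxy]cyclohexane-1,3-diol | O[C@H]1C[C@H](O)[C@@](C)(O[Si](CC)(CC)CC)[C@@H](O[Si](CC)(CC)CC)[C@@H]1CO[Si](c1ccccc1)(c1ccccc1)C(C)(C)C | intermediate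
18 | (4S,5S,6S)-6-{[(tert-butyldiphenylsilyl)oxy]methyl}-4-methyl-4,5-bis[(triethylsilyl)oxy]cyclohexane-1,3-dione | O=C1CC(=O)[C@@](C)(O[Si](CC)(CC)CC)[C@@H](O[Si](CC)(CC)CC)[C@@H]1CO[Si](c1ccccc1)(c1ccccc1)C(C)(C)C | intermediate
19 | (4S,5S,6S)-6-{[(tert-butyldiphenylsilyl)oxy]methyl}-4-methyl-3-oxo-4,5-bis[(triethylsilyl)oxy]cyclohex-1-en-1-yl trifluoromethanesulfonate | FC(F)(F)S(=O)(=O)OC1=CC(=O)[C@@](C)(O[Si](CC)(CC)CC)[C@@H](O[Si](CC)(CC)CC)[C@@H]1CO[Si](c1ccccc1)(c1ccccc1)C(C)(C)C | intermediate
20 | D-isoleucine, (2R,3R)-2-amino-3-methylpentanoic acid | CC[C@@H](C)[C@@H](N)C(=O)O | starting material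
21 | (2R,3R)-2-hydroxy-3-methylpentanoic acid | CC[C@@H](C)[C@@H](O)C(=O)O | intermediate
22 | (2R,3R)-2-hydroxy-N-methoxy-N,3-dimethylpentanamide | CC[C@@H](C)[C@@H](O)C(=O)N(C)OC | intermediate
23 | 1,4-bis(trimethylsilyl)buta-1,3-diyne | C[Si](C)(C)C#CC#C[Si](C)(C)C | starting material
24 | (6R,7R)-6-hydroxy-7-methyl-1-(trimethylsilyl)nona-1,3-diyn-5-one | CC[C@@H](C)[C@@H](O)C(=O)C#CC#C[Si](C)(C)C | intermediate
25 | (5S,6R,7R)-5,7-dimethyl-1-(trimethylsilyl)nona-1,3-diyne-5,6-diol | CC[C@@H](C)[C@@H](O)[C@@](C)(O)C#CC#C[Si](C)(C)C | intermediate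
26 | (3E,5S,6R,7R)-5,7-dimethyl-1-(trimethylsilyl)non-3-en-1-yne-5,6-diol | CC[C@@H](C)[C@@H](O)[C@@](C)(O)/C=C/C#C[Si](C)(C)C | intermediate (not isolated)
27 | (3E,5S,6R,7R)-5,7-dimethylnon-3-en-1-yne-5,6-diol | CC[C@@H](C)[C@@H](O)[C@@](C)(O)/C=C/C#C | intermediate
28 | (3E,5S,6R,7R)-5,7-dimethyl-5,6-bis[(triethylsilyl)oxy]non-3-en-1-yne | CC[C@@H](C)[C@@H](O[Si](CC)(CC)CC)[C@@](C)(O[Si](CC)(CC)CC)/C=C/C#C | intermediate
29 | enynone: ring B of 19 joined at C11 to the C10 alkyne carbon of 28, all five silyl ethers in place | CC[C@@H](C)[C@@H](O[Si](CC)(CC)CC)[C@@](C)(O[Si](CC)(CC)CC)/C=C/C#CC1=CC(=O)[C@@](C)(O[Si](CC)(CC)CC)[C@@H](O[Si](CC)(CC)CC)[C@@H]1CO[Si](c1ccccc1)(c1ccccc1)C(C)(C)C | intermediate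
30 | pentaol enynone: 29 without its five silyl groups | CC[C@@H](C)[C@@H](O)[C@@](C)(O)/C=C/C#CC1=CC(=O)[C@@](C)(O)[C@@H](O)[C@@H]1CO | intermediate (not isolated)
31 | (7S,8S,8aS)-3-[(1E,3S,4R,5R)-3,4-dihydroxy-3,5-dimethylhept-1-en-1-yl]-7,8-dihydroxy-7-methyl-1,7,8,8a-tetrahydro-6H-isochromen-6-one | CC[C@@H](C)[C@@H](O)[C@@](C)(O)/C=C/C1=CC2=CC(=O)[C@@](C)(O)[C@@H](O)[C@@H]2CO1 | target

Total step count: 22. Longest linear sequence: 14 steps (1 to 31 through steps 1–3, 6–14, 21 and 22); the chain half takes 6 steps and the boronate 2 steps before they join.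

Steps least certain to work

Step 10 (key step). The aldehyde may be reduced to the primary alcohol without C–C bond formation. The α-benzyloxy group at C13 may be lost reductively if the ketone is reduced first. Magnesium alkoxides may epimerise C16 or eliminate an ether from the β-alkoxy aldehyde, and the cis and facial selectivity may be eroded if the chair is not followed. The fallback leaves the reductive coupling altogether and sets out from 12, before the ozonolysis. Wittig methylenation of the C14 ketone (Ph3P=CH2, THF, 0 °C) gives the 1,7-diene (3S,5S,6R)-3,5-bis(benzyloxy)-6-{[(tert-butyldiphenylsilyl)oxy]methyl}-2-methylocta-1,7-diene F1. Ring-closing metathesis with the second-generation Grubbs catalyst RuCl2(=CHPh)(SIMes)(PCy3) gives the ring B cyclohexene with the C14=C15 alkene F2. Dihydroxylation (OsO4 cat., N-methylmorpholine N-oxide, acetone–water) should occur on the face opposite both allylic substituents (O13 and C17), which is the face required, and the route is rejoined at 15.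

Step 6. The catalyst may not override the small intrinsic bias of the β-alkoxy aldehyde (poor facial selectivity), and any Z to E isomerisation of 8 (or incomplete geometric purity from step 5) would leak into the anti diastereomer. The fallback replaces allylboration by an auxiliary-controlled aldol and sets out from 4. The dibutylboron enolate (Bu2BOTf, iPr2NEt, CH2Cl2, −78 °C) of the imide (R)-4-benzyl-3-{3-[(tert-butyldiphenylsilyl)oxy]propanoyl}oxazolidin-2-one F3 gives the Evans syn-aldol adduct F4, with the same C11 and C16 configurations as 10 and the imide carbonyl as C15. Benzylation with the trichloroacetimidate gives the benzyl ether F5. NaBH4 in THF–water removes the auxiliary to give the C15 primary alcohol F6. MeMgBr converts the Weinreb amide into the hydroxy methyl ketone F7, and Dess–Martin oxidation rejoins the route at 14.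

Step 14. Sulfonylation may compete at O13 (poor site selectivity), which would carry the alkyne to the wrong carbon. The fallback turns the same oxygen preference to use and sets out from 18. O-Methylation (Me2SO4, K2CO3, acetone) at the oxygen that proved more reactive gives, in that case, the C13 methyl enol ether with the C11 carbonyl retained F8. The lithium acetylide of 28 (n-BuLi, THF, −78 °C) adds to C11 to give the tertiary propargylic carbinol F9. Dilute acid then hydrolyses the enol ether with loss of water (Stork–Danheiser transposition) and rejoins the route at 29.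

Step 18. The magnesium alkoxide of 24 may add to its own ynone (5-endo closure to a furanone), or methyl may add in a conjugate sense, instead of the chelate-controlled 1,2-addition. The fallback masks the hydroxyl with a chelating ether and sets out from 22. p-Methoxybenzyl trichloroacetimidate with catalytic camphorsulfonic acid gives the p-methoxybenzyl ether of the Weinreb amide F10. The lithium diynide from 23 gives the α-(p-methoxybenzyloxy) diynone F11. MeMgBr adds under chelation by the ether oxygen, in the same facial sense, to give the tertiary carbinol F12. DDQ in CH2Cl2–pH 7 buffer removes the ether and rejoins the route at 25.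

Step 22. Basic fluoride may trigger retro-aldol cleavage at C14–C15 or elimination at C16 before ring A closes, or the conjugate addition may stall under the buffered conditions. The fallback separates the two events and changes the ring-closing mechanism; it sets out from 29. HF·pyridine buffered with pyridine in THF removes the silyl groups under weakly acidic conditions, and 30 is isolated. A monovalent gold catalyst ((Ph3P)AuCl, AgOTf, CH2Cl2, rt) then activates the alkyne for 6-endo hydroalkoxylation at C9, and the route is rejoined at 31. No new compound is made.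

Further compounds

F1 | step 10 | (3S,5S,6R)-3,5-bis(benzyloxy)-6-{[(tert-butyldiphenylsilyl)oxy]methyl}-2-methylocta-1,7-diene | C=C(C)[C@@H](OCc1ccccc1)C[C@H](OCc1ccccc1)[C@@H](CO[Si](c1ccccc1)(c1ccccc1)C(C)(C)C)C=C
F2 | step 10 | ring B cyclohexene with C14=C15, benzyl ethers at O11 and O13 and the silyl ether at O17 | c1ccccc1CO[C@H]2C[C@H](OCc1ccccc1)C(C)=C[C@@H]2CO[Si](c1ccccc1)(c1ccccc1)C(C)(C)C
F3 | step 6 | (R)-4-benzyl-3-{3-[(tert-butyldiphenylsilyl)oxy]propanoyl}oxazolidin-2-one | O=C(CCO[Si](c1ccccc1)(c1ccccc1)C(C)(C)C)N1[C@H](Cc2ccccc2)COC1=O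
F4 | step 6 | Evans syn-aldol adduct of 4 and F3 | CON(C)C(=O)[C@@H](OCc1ccccc1)C[C@H](O)[C@@H](CO[Si](c1ccccc1)(c1ccccc1)C(C)(C)C)C(=O)N1[C@H](Cc2ccccc2)COC1=O
F5 | step 6 | O11 benzyl ether of F4 | CON(C)C(=O)[C@@H](OCc1ccccc1)C[C@H](OCc1ccccc1)[C@@H](CO[Si](c1ccccc1)(c1ccccc1)C(C)(C)C)C(=O)N1[C@H](Cc2ccccc2)COC1=O
F6 | step 6 | C15 primary alcohol with the Weinreb amide retained | CON(C)C(=O)[C@@H](OCc1ccccc1)C[C@H](OCc1ccccc1)[C@@H](CO[Si](c1ccccc1)(c1ccccc1)C(C)(C)C)CO
F7 | step 6 | C15 primary alcohol with the C14 methyl ketone | CC(=O)[C@@H](OCc1ccccc1)C[C@H](OCc1ccccc1)[C@@H](CO[Si](c1ccccc1)(c1ccccc1)C(C)(C)C)CO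
F8 | step 14 | C13 methyl enol ether of 18 with the C11 carbonyl retained | O=C1C=C(OC)[C@@](C)(O[Si](CC)(CC)CC)[C@@H](O[Si](CC)(CC)CC)[C@@H]1CO[Si](c1ccccc1)(c1ccccc1)C(C)(C)C
F9 | step 14 | tertiary propargylic carbinol from addition of the acetylide of 28 to C11 of F8, both C11 epimers | CC[C@@H](C)[C@@H](O[Si](CC)(CC)CC)[C@@](C)(O[Si](CC)(CC)CC)/C=C/C#CC1(O)C=C(OC)[C@@](C)(O[Si](CC)(CC)CC)[C@@H](O[Si](CC)(CC)CC)[C@@H]1CO[Si](c1ccccc1)(c1ccccc1)C(C)(C)C
F10 | step 18 | (2R,3R)-N-methoxy-2-[(4-methoxybenzyl)oxy]-N,3-dimethylpentanamide | CC[C@@H](C)[C@@H](OCc1ccc(OC)cc1)C(=O)N(C)OC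
F11 | step 18 | (6R,7R)-6-[(4-methoxybenzyl)oxy]-7-methyl-1-(trimethylsilyl)nona-1,3-diyn-5-one | CC[C@@H](C)[C@@H](OCc1ccc(OC)cc1)C(=O)C#CC#C[Si](C)(C)C
F12 | step 18 | (5S,6R,7R)-6-[(4-methoxybenzyl)oxy]-5,7-dimethyl-1-(trimethylsilyl)nona-1,3-diyn-5-ol | CC[C@@H](C)[C@@H](OCc1ccc(OC)cc1)[C@@](C)(O)C#CC#C[Si](C)(C)C
F0 | step 22 | none | none
A1 | alternative 1 | ring B enone with C15 boronate, C16 hydroxymethyl and C14 methoxymethyl ether | O=C1C=C[C@@](C)(OCOC)[C@@H](B2OC(C)(C)C(C)(C)O2)[C@@H]1CO
A2 | alternative 1 | 4-(methoxymethoxy)-4-methylcyclohexa-2,5-dien-1-one | CC1(OCOC)C=CC(=O)C=C1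
A3 | alternative 1 | p-cresol | Cc1ccc(O)cc1
A4 | alternative 2 | azaphilone with C15 ketone and C16=C17 alkene | CC[C@@H](C)[C@@H](O)[C@@](C)(O)/C=C/C1=CC2=CC(=O)[C@@](C)(O)C(=O)C2=CO1
A5 | alternative 2 | 2,4-dihydroxy-3-methyl-6-(2-oxoalkenyl)benzaldehyde carrying the dihydroxylated chain | CC[C@@H](C)[C@@H](O)[C@@](C)(O)/C=C/C(=O)Cc1cc(O)c(C)c(O)c1C=O
A6 | alternative 3 | bicyclic dienyl ether with C13 as silyl-protected alcohol | CC[C@@H](C)[C@@H](O[Si](CC)(CC)CC)[C@@](C)(O[Si](CC)(CC)CC)/C=C/C1=CC2=C[C@@H](O[Si](CC)(CC)CC)[C@@](C)(O[Si](CC)(CC)CC)[C@@H](O[Si](CC)(CC)CC)[C@@H]2CO1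
A7 | alternative 3 | C17 ester of the chain enoic acid with the C11 vinyl cyclohexene | CC[C@@H](C)[C@@H](O[Si](CC)(CC)CC)[C@@](C)(O[Si](CC)(CC)CC)/C=C/C(=O)OC[C@@H]1C(C=C)=C[C@@H](O[Si](CC)(CC)CC)[C@@](C)(O[Si](CC)(CC)CC)[C@H]1O[Si](CC)(CC)CC
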